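## Retrosynthetic overview

1. 6 ⇒ 5: late allylic C–H hydroxylation at C4. No ring is touched.
2. 5 ⇒ 3: one bromonium-triggered cascade on an acyclic epoxy-diene. It makes C10–Br, C11–C6 and C7–O, breaks C3–O, and removes one H from the C3 methyl group.
3. Ring order inside the cascade: the bromocyclohexane forms first, then a six-membered oxonium ring (epoxonium 4), which expands to the oxepane.
4. 3 ⇒ 1: Appel bromination and Sharpless epoxidation of (E,E)-farnesol. The epoxide supplies both the C2 stereocentre and the ether oxygen.

**Locants.** "Cn" in the text means farnesane numbering: C1 = CH2Br carbon, C2 = OCH, C3 = C(=CH2), C4 = CHOH, C6 = ring-fusion CH, C7 = ring-fusion C(CH3)O, C10 = CHBr, C11 = CMe2. Benzoxepine locants appear only in names (C6 = 5a, C7 = 9a, C10 = 7, C11 = 6). The target is 2R,4R,6S,7S,10S.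

**Assumption.** The (R)-BINOL-derived catalyst of step 3 is taken to deliver Br+ to the face of C10=C11 that gives 10S. If the sense is the opposite, the (S)-catalyst is used.

## Route

**Step 1**
Reactants: 1 (2E,6E)-farnesol
Product: 2 (2S,3S)-2,3-epoxyfarnesol
Conditions: Ti(OiPr)4 (5 mol %), L-(+)-DET (7 mol %), TBHP (1.5 equiv, decane), 4 Å MS, CH2Cl2, −20 °C
Reagents that add atoms: tert-butyl hydroperoxide, CC(C)(C)OO
Why: In this Katsuki–Sharpless asymmetric epoxidation only the allylic C2=C3 alkene binds to titanium, and L-(+)-tartrate gives the (2S,3S)-epoxide of an E-allylic alcohol in about 95 % ee, which sets C2 of the target (C3 is sacrificial).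

**Step 2**
Reactants: 2 (2S,3S)-2,3-epoxyfarnesol
Product: 3 (2R,3S)-2-(bromomethyl)-3-[(3E)-4,8-dimethylnona-3,7-dien-1-yl]-3-methyloxirane
Conditions: CBr4 (1.2 equiv), PPh3 (1.25 equiv), 2,6-lutidine (0.2 equiv, buffer), CH2Cl2, −30 → 0 °C
Reagents that add atoms: carbon tetrabromide, BrC(Br)(Br)Br
Why: The Appel reaction is an SN2 displacement at the primary carbon under near-neutral conditions, so no stereocentre is touched (C2 changes from S to R only because CH2Br now outranks C3) and the epoxide and both alkenes survive.

**Step 3**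
Reactants: 3 (2R,3S)-2-(bromomethyl)-3-[(3E)-4,8-dimethylnona-3,7-dien-1-yl]-3-methyloxirane
Product: 5 (2R,5aS,7S,9aS)-7-bromo-2-(bromomethyl)-6,6,9a-trimethyl-3-methylidenedecahydro-1-benzoxepine, via tricyclic epoxonium ion 4 (not isolated)
Conditions: NBS (1.05 equiv), (R)-3,3′-diaryl-BINOL-derived thiophosphoramide Lewis-base catalyst (10 mol %), 4 Å MS, toluene/CH2Cl2 1:1, −78 °C; aq. Na2S2O3
Reagents that add atoms: N-bromosuccinimide, O=C1CCC(=O)N1Br
Why: Proposed new method: the catalyst-bound Br+ goes to one face of the most accessible terminal C10=C11 alkene, the E-C6=C7 alkene attacks C11 through a chair with Br equatorial (anti addition, giving 6S,7S,10S with H-6 and CH3-7 trans), the epoxide oxygen traps the C7 cation through a six-membered transition state to give epoxonium 4 (in the wanted diastereomer its CH(CH2Br) bridge lies anti to the axial C7 methyl), the tertiary C3–O bond then breaks rather than the secondary C2–O bond deactivated by CH2Br, which expands the ring to the oxepane while succinimide anion removes the most accessible proton from the C3 methyl group, so C2 keeps its Sharpless configuration; the closest known reaction types are catalytic enantioselective bromonium-induced polyene cyclisation, endo-selective epoxonium ring-expansion cascades of 1,5-diepoxides, and base-assisted opening of O-activated trisubstituted epoxides to 2-methylene alcohols.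

**Step 4**
Reactants: 5 (2R,5aS,7S,9aS)-7-bromo-2-(bromomethyl)-6,6,9a-trimethyl-3-methylidenedecahydro-1-benzoxepine
Product: 6 (2R,4R,5aS,7S,9aS)-7-bromo-2-(bromomethyl)-6,6,9a-trimethyl-3-methylidenedecahydro-1-benzoxepin-4-ol (target)
Conditions: SeO2 (0.3 equiv), TBHP (2 equiv, decane), CH2Cl2, 0 °C → rt
Reagents that add atoms: selenium dioxide, O=[Se]=O (catalytic oxygen carrier); tert-butyl hydroperoxide, CC(C)(C)OO (terminal oxygen source)
Why: This Riley allylic hydroxylation (ene reaction at the =CH2 terminus, then [2,3]-sigmatropic shift) returns the alkene to the exocyclic position, oxidises the C4 methylene rather than the hindered, electron-poor C2 methine (CH2 > CH), and delivers oxygen to the ring face opposite the 2-CH2Br and the axial C7 methyl, which gives 4R.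

**Stereochemical bookkeeping.**
- C2 is set in step 1, and its C–O bond is never broken.
- C6, C7 and C10 are set in step 3.
- C4 is set in step 4.
- A wrong-face bromonium on the major enantiomer of 3 gives a separable diastereomer. The enantiomer of 5 needs two minor events, so its level falls below that of 2.

## Compound list

1 | (2E,6E)-farnesol | CC(C)=CCC/C(C)=C/CC/C(C)=C/CO | starting material
2 | (2S,3S)-2,3-epoxyfarnesol | OC[C@@H]1O[C@@]1(C)CC/C=C(\C)CCC=C(C)C | intermediate
3 | (2R,3S)-2-(bromomethyl)-3-[(3E)-4,8-dimethylnona-3,7-dien-1-yl]-3-methyloxirane | BrC[C@@H]1O[C@@]1(C)CC/C=C(\C)CCC=C(C)C | intermediate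
4 | tricyclic epoxonium ion (O+ bonded to C2, C3 and C7; succinimidate counter-ion; not isolated) | BrC[C@@H]1[O+]2[C@@]1(C)CC[C@H]3C(C)(C)[C@@H](Br)CC[C@]23C | intermediate
5 | (2R,5aS,7S,9aS)-7-bromo-2-(bromomethyl)-6,6,9a-trimethyl-3-methylidenedecahydro-1-benzoxepine | C=C1CC[C@H]2C(C)(C)[C@@H](Br)CC[C@]2(C)O[C@H]1CBr | intermediate
6 | (2R,4R,5aS,7S,9aS)-7-bromo-2-(bromomethyl)-6,6,9a-trimethyl-3-methylidenedecahydro-1-benzoxepin-4-ol | C=C1[C@H](O)C[C@H]2C(C)(C)[C@@H](Br)CC[C@]2(C)O[C@H]1CBr | target

**Total step count:** 4. **Longest linear sequence:** 4.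

## Steps most likely to fail

**Step 3 (highest risk).** Four things can go wrong:
- Br+ may attack C6=C7 instead, with direct capture by the epoxide.
- The C7 cation may lose a proton before the oxygen traps it.
- A hydride may shift from C2 to C3.
- The C3 centre may lose the C4 proton instead of a methyl proton.

The fallback sets out from 2 and returns at 5. It replaces the epoxide terminator with a free hydroxyl and puts the alkene in place beforehand. A hydroxyl-directed Ti(OiPr)4-mediated epoxide-to-allylic-alcohol rearrangement, with proton loss from the C3 methyl, gives (2R,6E)-7,11-dimethyl-3-methylidenedodeca-6,10-diene-1,2-diol F1. Primary-selective Appel bromination (CBr4/PPh3, 1.05 equiv, −20 °C) gives (2R,6E)-1-bromo-7,11-dimethyl-3-methylidenedodeca-6,10-dien-2-ol F2. Bromonium polyene cyclisation with Et2SBr·SbCl5Br in MeNO2 at −25 °C then closes both rings, with the C2 hydroxyl attacking the C7 cation directly. The two diastereomers share the fixed C2 centre and are separated by chromatography to give 5.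

**Step 4.** The conversion may be low, over-oxidation to the enone may occur, or C2–H may be attacked.

The fallback sets out from 5 and returns at 6. It replaces C–H oxidation with alkene oxidation followed by rearrangement. Acid isomerisation (cat. TsOH, benzene, 50 °C) gives the more stable endocyclic alkene (2R,5aS,7S,9aS)-7-bromo-2-(bromomethyl)-3,6,6,9a-tetramethyl-2,5,5a,6,7,8,9,9a-octahydro-1-benzoxepine (palisadin B) F3. This compound is also the likely by-product of step 3, so the detour recovers that material too. mCPBA attacks the face opposite the 2-CH2Br and the C7 methyl to give palisadin B (3R,4R)-3,4-epoxide F4. Et2Al(TMP) in toluene at 0 °C effects syn-elimination with a proton of the C3 methyl group, which is cis to the epoxide hydrogen. This gives 6 with the same C4 configuration.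

**Step 2.** Bromide or traces of HBr may open the epoxide, and the epoxy bromide may be labile on silica.

The fallback sets out from 2 and returns at 5. It moves C1–Br bond formation to after the ring construction. MsCl/Et3N gives [(2S,3S)-3-[(3E)-4,8-dimethylnona-3,7-dien-1-yl]-3-methyloxiran-2-yl]methyl methanesulfonate F5. F5 is put through the step 3 cascade to give [(2R,5aS,7S,9aS)-7-bromo-6,6,9a-trimethyl-3-methylidenedecahydro-1-benzoxepin-2-yl]methyl methanesulfonate F6. LiBr in refluxing 2-butanone displaces only the primary mesylate to give 5, because the equatorial, neopentyl-type secondary bromide is inert.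

## Further compounds

F1 | step 3 | (2R,6E)-7,11-dimethyl-3-methylidenedodeca-6,10-diene-1,2-diol | OC[C@H](O)C(=C)CC/C=C(\C)CCC=C(C)C
F2 | step 3 | (2R,6E)-1-bromo-7,11-dimethyl-3-methylidenedodeca-6,10-dien-2-ol | BrC[C@H](O)C(=C)CC/C=C(\C)CCC=C(C)C
F3 | step 4 | (2R,5aS,7S,9aS)-7-bromo-2-(bromomethyl)-3,6,6,9a-tetramethyl-2,5,5a,6,7,8,9,9a-octahydro-1-benzoxepine (palisadin B) | CC1=CC[C@H]2C(C)(C)[C@@H](Br)CC[C@]2(C)O[C@H]1CBr
F4 | step 4 | palisadin B (3R,4R)-3,4-epoxide (oxirane oxygen on the face of H-2 and H-6) | C[C@@]12O[C@@H]1C[C@H]3C(C)(C)[C@@H](Br)CC[C@]3(C)O[C@H]2CBr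
F5 | step 2 | [(2S,3S)-3-[(3E)-4,8-dimethylnona-3,7-dien-1-yl]-3-methyloxiran-2-yl]methyl methanesulfonate | CS(=O)(=O)OC[C@@H]1O[C@@]1(C)CC/C=C(\C)CCC=C(C)C
F6 | step 2 | [(2R,5aS,7S,9aS)-7-bromo-6,6,9a-trimethyl-3-methylidenedecahydro-1-benzoxepin-2-yl]methyl methanesulfonate | C=C1CC[C@H]2C(C)(C)[C@@H](Br)CC[C@]2(C)O[C@H]1COS(C)(=O)=O
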